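Take 19.1% of the charge as the height where the left-handed product stops: it is the mean of the last readings, at 15.0 h, in the earlier runs below.

| flask | left-handed substrate | right-handed substrate | coupling partner | free catalyst | remark | time |
|---|---|---|---|---|---|---|
| Monday's | 0.087 M | 0.087 M | 2 equiv | 0.1 mol% | run made earlier |  |
| Sunday's | 0.087 M | 0.087 M | 1 equiv | 0.1 mol% | run made earlier |  |
| Tuesday's | 0.087 M | 0.087 M | 4 equiv | 0.1 mol% | run made earlier |  |
| ochre | 0.087 M | 0.087 M | 2.00 equiv | 0.1 mol% | everything together in a closed stirred flask, run for 25 h | 25 h |
| green | 0.087 M | 0.087 M | 2.00 equiv | 0.1 mol% | plug flow through a tube for 25 h, no back-mixing | 25 h |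
| grey | 0.087 M | 0.087 M | 2.00 equiv (fed, over 20.0 h) | 0.1 mol% | all but coupling partner at the start; coupling partner goes in evenly over 20.0 h, the run ends at 25 h | 25 h |
| violet | 0.087 M | 0.087 M | 2.00 equiv | 0.1 mol% | one stirred flow tank at steady state, fed with the mixture as stated, mean residence time 25 h |  |

- Monday's (time / h: left-handed product / %, left-handed substrate / %): 1.33: 8.9, 44.8; 2.50: 14.2, 40.1; 4.00: 18.6, 40.3; 8.00: 19.7, 41.8; 15.0: 17.4, 39.4
- Sunday's (time / h: left-handed product / %, left-handed substrate / %): 1.33: 5.6, 43.0; 4.00: 12.5, 41.2; 8.00: 18.2, 40.8; 10.0: 16.4, 40.6; 15.0: 20.4, 40.9
- Tuesday's (time / h: left-handed product / %, left-handed substrate / %): 3.00: 21.0, 42.7; 6.00: 17.9, 41.6; 10.0: 17.8, 42.4; 12.0: 18.4, 39.8; 15.0: 19.6, 41.2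

(standard deviation of a reading: 1 percentage point)

- free catalyst is single-handed; left-handed substrate and right-handed substrate are mirror images of each other, charged as a racemate, each of them at the stated concentration
- the stated concentrations are those of everything mixed, before any reaction; amounts are the same in each set-up
- the feed brings no volume worth counting
- the earlier runs were made in a closed, stirred flask

- the set-up with the highest amount of left-handed product at the outlet or at the end, in percent of the left-handed substrate and right-handed substrate together put in ("none" if the first two lie within 2 percentage points) (ochre / green / grey / violet / none)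
- amount of left-handed product at the outlet or at the end, in percent of the left-handed substrate and right-handed substrate together put in, ochre
- amount of left-handed product at the outlet or at the end, in percent of the left-handed substrate and right-handed substrate together put in, green
- amount of left-handed product at the outlet or at the end, in percent of the left-handed substrate and right-handed substrate together put in, grey
- amount of left-handed product at the outlet or at the end, in percent of the left-handed substrate and right-handed substrate together put in, violet

Read the product column first. At 1.33 h, Sunday's run with 1 equiv of coupling partner shows 5.6% and Monday's run with 2 equiv shows 8.9%, so more partner makes product faster. Now read the last row: 20.4%, 17.4% and 19.6% lie close together for a scatter of 1 percentage point, so partner moves the speed and leaves the height.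

Next read the substrate column. Treat the swap between the two substrates as fast, so that each holds half of what is not product, 40.4%; the last readings stand there, so substrate remains at the stop. In Sunday's run the product has used 38.2% of the partner, so 61.8% remains.

That points to the catalyst, loaded at 0.1 mol% on the left-handed substrate and so 0.0500% of both substrates together. Divide: 383 is the turnovers per catalyst, the product made by one catalyst before it is lost (turnover number).

Monday's first reading gives an approach to the stop of 0.471 h⁻¹. Over 25 h, ochre and green have 11.8 such spans, so reckon 19.1% for both. Grey's even feed counts as 15.0 h at full partner, and if that approach is the loss of catalyst, my estimate is 0.0861% of its catalyst live at the end, so reckon 19.1% there too. Violet's tank, with x for its 11.8 spans in the mean residence time, reaches the share x/(1+x) of the stop, which is 17.6%. My top two stand level at 19.1%, inside the margin of 2 points, so my answer is that no set-up wins.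

The forecast calls the stop “a fixed limit” and gives 19% for ochre, 19% for green, 18.9% for grey, 17.8% for violet, and best: none.

Ochre gives 19.3%, green 19.3%, grey 19.8% and violet 16.9%, so best is none.

    free catalyst + left-handed substrate ⇌ catalyst intermediate A (K = 19.0 L mol⁻¹, k = 86.0 L mol⁻¹ s⁻¹)
    free catalyst + right-handed substrate ⇌ catalyst intermediate B (K = 6.40 L mol⁻¹, k = 87.0 L mol⁻¹ s⁻¹)
    coupling partner + catalyst intermediate A → free catalyst + left-handed product (k = 0.790 L mol⁻¹ s⁻¹)
    coupling partner + catalyst intermediate B → free catalyst + right-handed product (k = 0.0130 L mol⁻¹ s⁻¹)
    left-handed substrate ⇌ right-handed substrate (k = 2.90 × 10⁻⁴ s⁻¹)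
    coupling partner + free catalyst → spent catalyst (k = 0.00290 L mol⁻¹ s⁻¹)

At 25.0 h, ochre holds >99.9% of its catalyst as spent catalyst, with 81% of its partner left. Grey's number moves with the catalyst: a neighbour of grey at 0.06 mol% has a share of 0.0300%, which times 383 is 11.5%, and that flask ends at 12.5%.

The runs stem from a simulated flask for an exercise; scatter was added.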